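## Retrosynthetic overview

1. The target gibberellin ⇐ its 13,15-bis(tert-butyldimethylsilyl) ether 2-(trimethylsilyl)ethyl 7-ester (all three groups fall to fluoride in one step). 3β-OH comes from a 3-ketone; ring A from a reductive aldol (C3–C4); ring B from an intramolecular Michael addition (C5–C6); C1–C3 from allylation at C10; C10–O and C19=O from singlet-oxygen dearomatization of a furan.
2. Ring D ⇐ intramolecular carbonyl-ene reaction (C8–C15) of an α-keto aldehyde onto a C8=C9 alkene; H9 by hydroxyl-directed hydrogenation; C17 by Lombardo methylenation.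
3. Ring C ⇐ Diels–Alder reaction forming C11–C12 and C13–C14 between the diene CH2=C(2-furyl)–C(=CH2)–CH2CH2OH and (2R)-2-tert-butyl-5-methylidene-1,3-dioxolan-4-one (from (R)-lactic acid; fixes the absolute configuration).
4. Enabling feature: in ring C, C8 and C9 are adjacent and each carries one ring methylene (C14, C11), while C13 carries both oxygen and the acyl-level carbon C16. Ring C is therefore the adduct of a 2,3-disubstituted butadiene (C11=C9–C8=C14) and a captodative alkene (C12=C13). The C9 substituent (C10, C5, C4, C19 and the lactone oxygen) is a masked 2-furyl group that polarises the diene.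
5. Order of ring formation: C (step 5) → D (step 7) → B (step 15) → A (step 18).

Key step: step 5

Remark: gibberellane numbering (C1–C19) and the usual α/β descriptors of the target are used for all intermediates; the 15-hydroxyl of the target lies on the side of ring D that faces the three-carbon bridge C9–C11–C12 (and C9–H9) and is called "endo" below; it is therefore trans to C6 across ring D.

## Route

Step 1
Reactants: 1 2-bromofuran; 2 but-3-yn-1-ol
Product: 3 4-(furan-2-yl)but-3-yn-1-ol
Conditions: PdCl2(PPh3)2 (2 mol %), CuI (4 mol %), Et3N, 50 °C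
Reagents that add atoms: none
Why: Sonogashira coupling of the 2-halofuran with the terminal alkyne tolerates the free primary alcohol and creates no stereocentre.

Step 2
Reactants: 3 4-(furan-2-yl)but-3-yn-1-ol
Product: 4 4-(furan-2-yl)-3-methylidenepent-4-en-1-ol
Conditions: ethylene (1 atm), second-generation Grubbs catalyst RuCl2(=CHPh)(H2IMes)(PCy3) (5 mol %), CH2Cl2, 40 °C
Reagents that add atoms: ethylene, C=C
Why: Cross enyne metathesis with ethylene turns the internal alkyne into the 2,3-disubstituted buta-1,3-diene; the two new =CH2 groups (future C11 and C14) come from ethylene and no stereocentre is formed.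

Step 3
Reactants: 5 (R)-lactic acid; 6 pivalaldehyde
Product: 7 (2R,5R)-2-tert-butyl-5-methyl-1,3-dioxolan-4-one
Conditions: TsOH·H2O (cat.), H2SO4 (cat.), pentane, reflux, Dean–Stark trap; crystallisation at −78 °C
Reagents that add atoms: none
Why: Acid-catalysed acetalisation under thermodynamic control should give the cis-dioxolanone, the lactate stereocentre inducing the acetal centre (2R), and the cis isomer is purified by crystallisation.

Step 4
Reactants: 7 (2R,5R)-2-tert-butyl-5-methyl-1,3-dioxolan-4-one
Product: 9 (2R)-2-tert-butyl-5-methylidene-1,3-dioxolan-4-one, via bromide 8 (not isolated)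
Conditions: NBS, AIBN (cat.), cyclohexane, reflux; filtration; Et3N, Et2O, 0 °C to rt
Reagents that add atoms: none
Why: Wohl–Ziegler bromination at the captodative C5–H followed by E2 loss of HBr gives the methylidene dienophile, whose only stereocentre is the untouched (2R) acetal carbon.

Step 5
Reactants: 4 4-(furan-2-yl)-3-methylidenepent-4-en-1-ol; 9 (2R)-2-tert-butyl-5-methylidene-1,3-dioxolan-4-one
Product: 10 (2R,5S)-2-tert-butyl-8-(furan-2-yl)-7-(2-hydroxyethyl)-1,3-dioxaspiro[4.5]dec-7-en-4-one
Conditions: toluene, BHT (cat.), 80 °C, sealed tube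
Reagents that add atoms: none
Why: Thermal normal-demand Diels–Alder reaction (concerted, asynchronous [4+2]); the closest known type is the auxiliary-controlled cycloaddition of 2-tert-butyl-5-methylidene-1,3-dioxolan-4-ones with acyclic dienes. Ring C is closed in a six-membered suprafacial [π4s+π2s] mode that forms C11–C12 and C13–C14 together. The only new stereocentre, C13, is controlled by the acetal tert-butyl group: the diene adds to the face of C12=C13 anti to it, which with the (2R) auxiliary should give (5S), the configuration of C13 in the target, with its oxygen and the acyl carbon C16 already attached. The selectivity needed is regiochemical ("para": C13 to C14, C12 to C11): the furyl group conjugated to C9 puts the largest HOMO coefficient on C11, and the captodative alkene has its largest LUMO coefficient on the CH2 terminus C12, so these termini pair, while the alkyl group on C8 opposes only weakly. The tetrasubstituted, furyl-polarised C8=C9 alkene left behind is the ene component needed for ring D.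

Step 6
Reactants: 10 (2R,5S)-2-tert-butyl-8-(furan-2-yl)-7-(2-hydroxyethyl)-1,3-dioxaspiro[4.5]dec-7-en-4-one
Product: 11 (1,3-dithian-2-yl)[(1S)-4-(furan-2-yl)-1-hydroxy-3-(2-hydroxyethyl)cyclohex-3-en-1-yl]methanone
Conditions: 1,3-dithiane (4.5 equiv), n-BuLi (4.2 equiv), THF, −30 °C; then 10, −78 to −20 °C; aq. NH4Cl
Reagents that add atoms: 1,3-dithiane (used as 2-lithio-1,3-dithiane), C1CSCSC1
Why: Nucleophilic acyl substitution on the activated acetal ester by the Corey–Seebach reagent: the tetrahedral intermediate collapses with loss of pivalaldehyde to free the C13 hydroxyl, and the acidic C–H of the acyl dithiane is deprotonated by excess reagent, which should prevent a second addition; C13 is not touched.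

Step 7
Reactants: 11 (1,3-dithian-2-yl)[(1S)-4-(furan-2-yl)-1-hydroxy-3-(2-hydroxyethyl)cyclohex-3-en-1-yl]methanone
Product: 13 2-(furan-2-yl)-5,7-dihydroxy-1-(2-hydroxyethyl)bicyclo[3.2.1]oct-2-en-6-one (7-OH endo; gibberellane C8, C13 as in the target, C9=C11, 16-ketone), via keto aldehyde 12 (not isolated)
Conditions: MeI, CaCO3, MeCN/H2O (9:1), 45 °C; then toluene, 4 Å molecular sieves, 80 °C
Reagents that add atoms: water, O
Why: Alkylative hydrolysis of the dithiane unmasks the α-keto aldehyde, which should undergo an intramolecular carbonyl-ene reaction (type 1, five-membered ring): C15 bonds to C8, the alkene carbon β to the furan, and the aldehyde oxygen takes a hydrogen from C11 through a six-membered transition state, so ring D can only close cis-bridged from C13 (fixing C8) and the new hydroxyl must lie on the side of C9 (endo).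

Step 8
Reactants: 13 the ene product
Product: 14 2-(furan-2-yl)-5,7-dihydroxy-1-(2-hydroxyethyl)bicyclo[3.2.1]octan-6-one with 9β-H (furyl axial on ring C, syn to the C14 bridge; 15-OH endo)
Conditions: [Ir(cod)(PCy3)(py)]PF6 (5 mol %), H2 (1 atm), CH2Cl2, 0 °C to rt
Reagents that add atoms: none
Why: Hydroxyl-directed homogeneous hydrogenation with the cationic iridium complex [Ir(cod)(PCy3)(py)]PF6: the endo 15-OH lies below the C9=C11 bond and should deliver hydrogen to the face of C9 turned toward the C15–C16 bridge, giving 9β-H; furan and ketone are not reduced.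

Step 9
Reactants: 14 the saturated triol ketone
Product: 16 2-[2-(furan-2-yl)-5,7-dihydroxy-6-oxobicyclo[3.2.1]octan-1-yl]acetic acid (C7 carboxylic acid; 13-OH and 15-OH free), via aldehyde 15 (not isolated)
Conditions: TEMPO (0.2 equiv), PhI(OAc)2 (2.5 equiv), MeCN/H2O (1:1), 0 °C to rt
Reagents that add atoms: water, O
Why: Oxoammonium (TEMPO) oxidation is selective for the primary alcohol and in aqueous acetonitrile carries the aldehyde hydrate on to the acid; because the endo 15-OH is trans to C6 across ring D, a lactol or γ-lactone would be a trans-fused bicyclo[3.3.0] system and should not intervene, and no stereocentre is touched.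

Step 10
Reactants: 16 the C7 carboxylic acid
Product: 17 2-(trimethylsilyl)ethyl 2-[2-(furan-2-yl)-5,7-dihydroxy-6-oxobicyclo[3.2.1]octan-1-yl]acetate
Conditions: 2-(trimethylsilyl)ethanol (3 equiv), DCC (1.3 equiv), DMAP (0.2 equiv), CH2Cl2, 0 °C to rt
Reagents that add atoms: 2-(trimethylsilyl)ethanol, C[Si](C)(C)CCO
Why: Steglich esterification: the acylpyridinium intermediate is intercepted by the excess primary alcohol much faster than by the hindered secondary and tertiary hydroxyls of the substrate, and this ester is chosen because fluoride removes it at the end without hydrolytic conditions.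

Step 11
Reactants: 17 the 2-(trimethylsilyl)ethyl ester
Product: 18 2-(trimethylsilyl)ethyl 2-[5,7-bis(tert-butyldimethylsilyloxy)-2-(furan-2-yl)-6-oxobicyclo[3.2.1]octan-1-yl]acetate (13,15-bis-silyl ether of the 17-nor-16-ketone)
Conditions: TBSOTf (3.5 equiv), 2,6-lutidine (6 equiv), CH2Cl2, −78 °C to rt
Reagents that add atoms: tert-butyldimethylsilyl trifluoromethanesulfonate, CC(C)(C)[Si](C)(C)OS(=O)(=O)C(F)(F)F
Why: The silyl triflate with 2,6-lutidine silylates hindered secondary and tertiary alcohols, and capping both α-ketol hydroxyls blocks acyloin shifts and shields the 15-OH from the later base, hydride and oxidant; no stereocentre is touched.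

Step 12
Reactants: 18 the bis-silyl ether ketone
Product: 19 2-(trimethylsilyl)ethyl 2-[5,7-bis(tert-butyldimethylsilyloxy)-2-(furan-2-yl)-6-methylidenebicyclo[3.2.1]octan-1-yl]acetate (C16=C17H2)
Conditions: Zn, CH2Br2, TiCl4, THF (reagent pre-formed at 5 °C); 18 in CH2Cl2, 0 °C to rt
Reagents that add atoms: dibromomethane, BrCBr
Why: Lombardo methylenation is non-basic and suited to hindered, α-oxygenated bicyclo[3.2.1]octanones, so the 16-ketone should be converted into the exocyclic alkene without epimerisation at C15 and without attack on the ester.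

Step 13
Reactants: 19 the 16-methylidene furan
Product: 21 γ-hydroxybutenolide (5-hydroxyfuran-2(5H)-one bonded through C5 = C10 to C9; C19 is the lactone carbonyl, C4=C5 the ring alkene; C10 epimers), via endoperoxide 20 (not isolated)
Conditions: O2, tetraphenylporphyrin (cat.), visible light, i-Pr2NEt, CH2Cl2, −78 °C to rt
Reagents that add atoms: dioxygen, O=O
Why: [4+2] cycloaddition of singlet oxygen to the furan followed by base-induced Kornblum–DeLaMare fragmentation at the C19–H gives the hydroxybutenolide; the furan should react far faster than the 1,1-disubstituted alkene, and C10 is still a hemiketal.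

Step 14
Reactants: 21 the γ-hydroxybutenolide
Product: 23 10β-allyl butenolide (allyl = C1–C3 on C10, lactone O10 α, C4=C5 unsaturated), via hydroxy acid 22 (not isolated)
Conditions: allyl bromide (3 equiv), In powder (2 equiv), THF/H2O (3:1), rt; then aq. NaH2PO4
Reagents that add atoms: allyl bromide, C=CCBr
Why: Indium-mediated Barbier allylation of the ring-opened (Z)-4-oxo-enoic acid tautomer (1,2-addition to the C10 ketone) and relactonisation; Felkin–Anh addition anti to the quaternary C8, with the small carbonyl oxygen turned over ring C, should place the allyl group β (syn to H9) and O10 α.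

Step 15
Reactants: 23 the 10β-allyl butenolide
Product: 25 ring-B-closed Mannich base (C5–C6 bond, 5β-H, 6α-H; C4 bearing H and CH2NMe2, C4 epimers), via lithium enolate 24 (not isolated)
Conditions: LiN(SiMe3)2 (1.3 equiv), THF, −78 to −40 °C; then N,N-dimethylmethylideneammonium iodide (2 equiv), −78 °C to rt; aq. NH4Cl
Reagents that add atoms: N,N-dimethylmethylideneammonium iodide, C=[N+](C)C.[I-]
Why: Intramolecular Michael addition (5-exo-trig) of the lithium enolate of the C7 ester (carbon C6) to C5 of the butenolide closes ring B: C5 is fixed by the obligatory cis fusion of ring B to the butanolide dictated by C10, the ester on C6 should take the convex face trans to C4 (the natural arrangement, and C6 remains epimerisable toward it), and the C4 lactone enolate is trapped in a Mannich reaction.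

Step 16
Reactants: 25 the Mannich base
Product: 27 4-methylidene lactone (C4=C18H2; 10β-allyl), via ammonium iodide 26 (not isolated)
Conditions: MeI, MeOH, rt; then DBU, CH2Cl2, rt
Reagents that add atoms: none
Why: Quaternisation and E1cB (Hofmann-type) elimination is the standard α-methylenation of a lactone and removes the C4 stereocentre.

Step 17
Reactants: 27 the 4-methylidene lactone
Product: 28 aldehyde (10β-(3-oxopropyl); C3 = CHO)
Conditions: PdCl2(PhCN)2 (12 mol %), CuCl2·2H2O (12 mol %), AgNO2 (6 mol %), t-BuOH/MeNO2 (15:1), O2 (1 atm), rt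
Reagents that add atoms: dioxygen, O=O
Why: Nitrite-modified, aldehyde-selective (anti-Markovnikov) Wacker oxidation of the monosubstituted alkene, helped by the homoallylic C10–O; the hindered 1,1-disubstituted and the conjugated alkenes should not react.

Step 18
Reactants: 28 the aldehyde
Product: 29 fully protected target as a mixture of C3 epimers (ring A closed; C4 quaternary with 18-methyl β and C19 α)
Conditions: [(Ph3P)CuH]6 (0.4 equiv of hexamer), toluene, −40 to 0 °C; aq. NH4Cl
Reagents that add atoms: none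
Why: Copper hydride reductive aldol cyclisation: conjugate reduction of the α-methylene lactone generates the C4 enolate regiospecifically (turning =CH2 into the C18 methyl), and this closes ring A on the C3 aldehyde; C4 is fixed because the three-carbon tether from C10 can reach only one face of the lactone enolate, while C3 is not controlled.

Step 19
Reactants: 29 the C3 epimer mixture
Product: 30 3-oxo compound (13,15-bis-silyl ether, 7-ester)
Conditions: Dess–Martin periodinane, NaHCO3, CH2Cl2, 0 °C to rt
Reagents that add atoms: none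
Why: Dess–Martin oxidation merges both C3 epimers into one ketone; the 13- and 15-oxygens are silylated and cannot be oxidised.

Step 20
Reactants: 30 the 3-ketone
Product: 31 fully protected target with 3β-OH
Conditions: K[(s-Bu)3BH] (1.5 equiv), THF, −78 °C; aq. NH4Cl
Reagents that add atoms: none
Why: The bulky trialkylborohydride should attack the cyclohexanone from the equatorial direction and give the axial 3β alcohol (trans to the lactone bridge); lactone, ester and alkene are inert at −78 °C.

Step 21
Reactants: 31 the 3β-hydroxy bis-silyl ether ester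
Product: 33 the target gibberellin, via tetrabutylammonium carboxylate 32 (not isolated)
Conditions: Bu4NF (6 equiv), THF, 0 °C to rt; then cold 0.5 M HCl to pH 3
Reagents that add atoms: none
Why: Fluoride cleaves both silyl ethers and triggers β-elimination of the 2-(trimethylsilyl)ethyl ester (loss of ethylene and Me3SiF), so the acid and both hydroxyls are freed in one non-hydrolytic operation that leaves the 19,10-lactone closed and should avoid retro-aldol epimerisation at C3.

## Compound list

1 | 2-bromofuran | Brc1ccco1 | starting material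
2 | but-3-yn-1-ol | C#CCCO | starting material
3 | 4-(furan-2-yl)but-3-yn-1-ol | OCCC#Cc1ccco1 | intermediate
4 | 4-(furan-2-yl)-3-methylidenepent-4-en-1-ol | OCCC(=C)C(=C)c1ccco1 | intermediate
5 | (R)-lactic acid | C[C@@H](O)C(=O)O | starting material
6 | pivalaldehyde | CC(C)(C)C=O | starting material
7 | (2R,5R)-2-tert-butyl-5-methyl-1,3-dioxolan-4-one | C[C@H]1O[C@@H](C(C)(C)C)OC1=O | intermediate
8 | (2S)-5-bromo-2-tert-butyl-5-methyl-1,3-dioxolan-4-one (C5 not defined) | CC1(Br)O[C@@H](C(C)(C)C)OC1=O | intermediate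
9 | (2R)-2-tert-butyl-5-methylidene-1,3-dioxolan-4-one | C=C1O[C@@H](C(C)(C)C)OC1=O | intermediate
10 | (2R,5S)-2-tert-butyl-8-(furan-2-yl)-7-(2-hydroxyethyl)-1,3-dioxaspiro[4.5]dec-7-en-4-one | OCCC1=C(c2ccco2)CC[C@@]3(C1)O[C@@H](C(C)(C)C)OC3=O | intermediate
11 | (1,3-dithian-2-yl)[(1S)-4-(furan-2-yl)-1-hydroxy-3-(2-hydroxyethyl)cyclohex-3-en-1-yl]methanone | OCCC1=C(c2ccco2)CC[C@](O)(C1)C(=O)C1SCCCS1 | intermediate
12 | 2-[(1S)-4-(furan-2-yl)-1-hydroxy-3-(2-hydroxyethyl)cyclohex-3-en-1-yl]-2-oxoacetaldehyde | OCCC1=C(c2ccco2)CC[C@](O)(C1)C(=O)C=O | intermediate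
13 | 2-(furan-2-yl)-5,7-dihydroxy-1-(2-hydroxyethyl)bicyclo[3.2.1]oct-2-en-6-one, 7-OH endo | O=C1[C@@H](O)[C@]2(CCO)C[C@@]1(O)CC=C2c1ccco1 | intermediate
14 | 2-(furan-2-yl)-5,7-dihydroxy-1-(2-hydroxyethyl)bicyclo[3.2.1]octan-6-one, 9β-H, 15-OH endo | O=C1[C@@H](O)[C@]2(CCO)C[C@@]1(O)CC[C@H]2c1ccco1 | intermediate
15 | 2-[2-(furan-2-yl)-5,7-dihydroxy-6-oxobicyclo[3.2.1]octan-1-yl]acetaldehyde (C7 aldehyde) | O=C1[C@@H](O)[C@]2(CC=O)C[C@@]1(O)CC[C@H]2c1ccco1 | intermediate
16 | 2-[2-(furan-2-yl)-5,7-dihydroxy-6-oxobicyclo[3.2.1]octan-1-yl]acetic acid (C7 acid) | O=C1[C@@H](O)[C@]2(CC(=O)O)C[C@@]1(O)CC[C@H]2c1ccco1 | intermediate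
17 | 2-(trimethylsilyl)ethyl 2-[2-(furan-2-yl)-5,7-dihydroxy-6-oxobicyclo[3.2.1]octan-1-yl]acetate | O=C1[C@@H](O)[C@]2(CC(=O)OCC[Si](C)(C)C)C[C@@]1(O)CC[C@H]2c1ccco1 | intermediate
18 | 2-(trimethylsilyl)ethyl 2-[5,7-bis(tert-butyldimethylsilyloxy)-2-(furan-2-yl)-6-oxobicyclo[3.2.1]octan-1-yl]acetate | O=C1[C@@H](O[Si](C)(C)C(C)(C)C)[C@]2(CC(=O)OCC[Si](C)(C)C)C[C@@]1(O[Si](C)(C)C(C)(C)C)CC[C@H]2c1ccco1 | intermediate
19 | 2-(trimethylsilyl)ethyl 2-[5,7-bis(tert-butyldimethylsilyloxy)-2-(furan-2-yl)-6-methylidenebicyclo[3.2.1]octan-1-yl]acetate | C=C1[C@@H](O[Si](C)(C)C(C)(C)C)[C@]2(CC(=O)OCC[Si](C)(C)C)C[C@@]1(O[Si](C)(C)C(C)(C)C)CC[C@H]2c1ccco1 | intermediate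
20 | furan 2,5-endoperoxide of 19 | C=C1[C@@H](O[Si](C)(C)C(C)(C)C)[C@]2(CC(=O)OCC[Si](C)(C)C)C[C@@]1(O[Si](C)(C)C(C)(C)C)CC[C@H]2C34OOC(C=C3)O4 | intermediate
21 | γ-hydroxybutenolide (C10 hemiketal, both epimers; C19 lactone carbonyl) | C=C1[C@@H](O[Si](C)(C)C(C)(C)C)[C@]2(CC(=O)OCC[Si](C)(C)C)C[C@@]1(O[Si](C)(C)C(C)(C)C)CC[C@H]2C3(O)C=CC(=O)O3 | intermediate
22 | 10-allyl-10-hydroxy (Z)-4,5-unsaturated C19 acid (allyl β, OH α) | C=C1[C@@H](O[Si](C)(C)C(C)(C)C)[C@]2(CC(=O)OCC[Si](C)(C)C)C[C@@]1(O[Si](C)(C)C(C)(C)C)CC[C@H]2[C@](O)(CC=C)/C=C\C(=O)O | intermediate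
23 | 10β-allyl butenolide (O10 α, C4=C5) | C=C1[C@@H](O[Si](C)(C)C(C)(C)C)[C@]2(CC(=O)OCC[Si](C)(C)C)C[C@@]1(O[Si](C)(C)C(C)(C)C)CC[C@H]2[C@]3(CC=C)C=CC(=O)O3 | intermediate
24 | lithium C4 lactone enolate after ring B closure | C=C1[C@@H](O[Si](C)(C)C(C)(C)C)[C@]23C[C@@]1(O[Si](C)(C)C(C)(C)C)CC[C@H]2[C@@]4(CC=C)OC(O[Li])=C[C@H]4[C@@H]3C(=O)OCC[Si](C)(C)C | intermediate
25 | ring-B-closed Mannich base (5β-H, 6α-H; C4 with H and CH2NMe2, epimers) | C=C1[C@@H](O[Si](C)(C)C(C)(C)C)[C@]23C[C@@]1(O[Si](C)(C)C(C)(C)C)CC[C@H]2[C@@]4(CC=C)OC(=O)C(CN(C)C)[C@H]4[C@@H]3C(=O)OCC[Si](C)(C)C | intermediate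
26 | trimethylammonium iodide of 25 | C=C1[C@@H](O[Si](C)(C)C(C)(C)C)[C@]23C[C@@]1(O[Si](C)(C)C(C)(C)C)CC[C@H]2[C@@]4(CC=C)OC(=O)C(C[N+](C)(C)C)[C@H]4[C@@H]3C(=O)OCC[Si](C)(C)C.[I-] | intermediate
27 | 4-methylidene lactone, 10β-allyl | C=C1[C@@H](O[Si](C)(C)C(C)(C)C)[C@]23C[C@@]1(O[Si](C)(C)C(C)(C)C)CC[C@H]2[C@@]4(CC=C)OC(=O)C(=C)[C@H]4[C@@H]3C(=O)OCC[Si](C)(C)C | intermediate
28 | 4-methylidene lactone, 10β-(3-oxopropyl) | C=C1[C@@H](O[Si](C)(C)C(C)(C)C)[C@]23C[C@@]1(O[Si](C)(C)C(C)(C)C)CC[C@H]2[C@@]4(CCC=O)OC(=O)C(=C)[C@H]4[C@@H]3C(=O)OCC[Si](C)(C)C | intermediate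
29 | fully protected target, C3 epimer mixture | C=C1[C@@H](O[Si](C)(C)C(C)(C)C)[C@]23C[C@@]1(O[Si](C)(C)C(C)(C)C)CC[C@H]2[C@@]45CCC(O)[C@@](C)(C(=O)O4)[C@H]5[C@@H]3C(=O)OCC[Si](C)(C)C | intermediate
30 | 3-oxo compound (13,15-bis-silyl ether, 7-ester) | C=C1[C@@H](O[Si](C)(C)C(C)(C)C)[C@]23C[C@@]1(O[Si](C)(C)C(C)(C)C)CC[C@H]2[C@@]45CCC(=O)[C@@](C)(C(=O)O4)[C@H]5[C@@H]3C(=O)OCC[Si](C)(C)C | intermediate
31 | fully protected target with 3β-OH (13,15-bis-silyl ether, 2-(trimethylsilyl)ethyl 7-ester) | C=C1[C@@H](O[Si](C)(C)C(C)(C)C)[C@]23C[C@@]1(O[Si](C)(C)C(C)(C)C)CC[C@H]2[C@@]45CC[C@H](O)[C@@](C)(C(=O)O4)[C@H]5[C@@H]3C(=O)OCC[Si](C)(C)C | intermediate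
32 | tetrabutylammonium 7-carboxylate of the target | C=C1[C@@H](O)[C@]23C[C@@]1(O)CC[C@H]2[C@@]12CC[C@H](O)[C@@](C)(C(=O)O1)[C@H]2[C@@H]3C(=O)[O-].CCCC[N+](CCCC)(CCCC)CCCC | intermediate
33 | target gibberellin: 3β,13,15-trihydroxy-16-methylidene 19,10-lactone 7-carboxylic acid of the C19 gibberellin skeleton (15-OH endo) | C=C1[C@@H](O)[C@]23C[C@@]1(O)CC[C@H]2[C@@]12CC[C@H](O)[C@@](C)(C(=O)O1)[C@H]2[C@@H]3C(=O)O | target

## Step count and risks

Total steps: 21. Longest linear sequence: 19 steps (steps 1, 2, 5–21); the dienophile branch (steps 3, 4) joins at step 5.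

Steps most likely to fail:

**Step 5 (key Diels–Alder reaction).** The diene may be consumed by self-dimerisation at the temperature needed, and the alkyl group on C8 may steer part of the cycloaddition to the regioisomeric orientation. The fallback sets out from 4 and comes back at 11. The hydroxyl of 4 is silylated (TBSCl, imidazole) to give silyl ether diene F1. F1 is combined at low temperature with 2-(benzoyloxy)acrolein under iminium catalysis by the triflimide salt of an enantiopure 1,1'-binaphthyl-2,2'-diamine (enantiomer chosen for the (S) adduct) to give aldehyde benzoate F2. The LUMO-lowered, more polarised dienophile should sharpen the "para" preference and react below the dimerisation temperature. Addition of 2-lithio-1,3-dithiane to the aldehyde, then K2CO3 in methanol to remove the benzoate, gives dithianyl diol F3. Parikh–Doering oxidation of the secondary carbinol gives keto dithiane silyl ether F4, and HF·pyridine removes the silyl group to return to 11.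

**Step 14 (allylation at C10).** The allyl nucleophile may add to both faces of the freely rotating C10 ketone if the Felkin–Anh bias is weak, and the wrong C10 epimer would carry the lactone to the wrong face of ring B. The fallback sets out from 21 and comes back at 23, and it replaces substrate control by reagent control. Esterification of the open form with TMSCHN2 gives methyl (Z)-keto enoate F5. Allylboration of the C10 ketone of F5 with allyldiisopropoxyborane, catalysed by an enantiopure 3,3'-dibromo-1,1'-bi-2-naphthol (enantiomer chosen for the β-allyl adduct), gives tertiary alcohol F6. Warming F6 with catalytic pyridinium p-toluenesulfonate in toluene closes the (Z)-γ-hydroxy enoate to butenolide 23 with loss of methanol.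

**Step 18 (reductive aldol).** The copper hydride may reduce the aldehyde directly, or the copper enolate may be protonated before it cyclises. The fallback sets out from 28 and comes back at 30. Pinnick oxidation (NaClO2, NaH2PO4, 2-methylbut-2-ene) gives carboxylic acid F7, and TMSCHN2 gives methyl ester F8. Conjugate reduction of the α-methylene lactone with Li[(s-Bu)3BH] at −78 °C generates the C4 enolate with no free aldehyde present, and this closes ring A by Dieckmann-type acylation on the methyl ester to give the 3-ketone 30 directly.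

Further compounds
F1 | step 5 | tert-butyl{[4-(furan-2-yl)-3-methylidenepent-4-en-1-yl]oxy}dimethylsilane | C=C(c1ccco1)C(=C)CCO[Si](C)(C)C(C)(C)C
F2 | step 5 | (1S)-3-[2-(tert-butyldimethylsilyloxy)ethyl]-1-formyl-4-(furan-2-yl)cyclohex-3-en-1-yl benzoate | O=C[C@]1(OC(=O)c2ccccc2)CCC(c2ccco2)=C(CCO[Si](C)(C)C(C)(C)C)C1
F3 | step 5 | (1S)-3-[2-(tert-butyldimethylsilyloxy)ethyl]-1-[(1,3-dithian-2-yl)(hydroxy)methyl]-4-(furan-2-yl)cyclohex-3-en-1-ol (carbinol epimers) | OC([C@]1(O)CCC(c2ccco2)=C(CCO[Si](C)(C)C(C)(C)C)C1)C1SCCCS1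
F4 | step 5 | tert-butyldimethylsilyl ether of 11 at the primary hydroxyl | O=C([C@]1(O)CCC(c2ccco2)=C(CCO[Si](C)(C)C(C)(C)C)C1)C1SCCCS1
F5 | step 14 | methyl (Z)-4-oxo-enoate, open-chain methyl ester of 21 | C=C1[C@@H](O[Si](C)(C)C(C)(C)C)[C@]2(CC(=O)OCC[Si](C)(C)C)C[C@@]1(O[Si](C)(C)C(C)(C)C)CC[C@H]2C(=O)/C=C\C(=O)OC
F6 | step 14 | methyl ester of 22 (10-allyl-10-hydroxy (Z)-enoate; allyl β, OH α) | C=C1[C@@H](O[Si](C)(C)C(C)(C)C)[C@]2(CC(=O)OCC[Si](C)(C)C)C[C@@]1(O[Si](C)(C)C(C)(C)C)CC[C@H]2[C@](O)(CC=C)/C=C\C(=O)OC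
F7 | step 18 | C3 carboxylic acid from 28 (10β-(2-carboxyethyl), 4-methylidene lactone) | C=C1[C@@H](O[Si](C)(C)C(C)(C)C)[C@]23C[C@@]1(O[Si](C)(C)C(C)(C)C)CC[C@H]2[C@@]4(CCC(=O)O)OC(=O)C(=C)[C@H]4[C@@H]3C(=O)OCC[Si](C)(C)C
F8 | step 18 | methyl ester of F7 | C=C1[C@@H](O[Si](C)(C)C(C)(C)C)[C@]23C[C@@]1(O[Si](C)(C)C(C)(C)C)CC[C@H]2[C@@]4(CCC(=O)OC)OC(=O)C(=C)[C@H]4[C@@H]3C(=O)OCC[Si](C)(C)C
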